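**Plan**

1. Numbering of the central benzene ring: C1 carries the 6-methoxyindol-3-yl group, C4 the 5-hydroxyindol-3-yl group, and C2, C3, C5, C6 the four methoxy groups. The retrosynthesis first removes the N-silyl and O-benzyl groups and the two O–CH3 bonds at C3 and C6, which leaves a hydroquinone.
2. It then cuts ring bond C5–C6 (electrocyclization; in the reverse sense the C3–C6 bond of a cyclobutenone returns), then C3–C4 (vinyllithium plus cyclobutenedione), then the C1–indole C3 bond (lithioindole plus dimethyl squarate).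
3. Enabling feature: the central ring is fully substituted, with oxygen on C2, C3, C5 and C6 and the indol-3-yl groups para on C1 and C4. The unit C6–C1–C2–C3 (O, indolyl, O, O) is the four-carbon ring of an aryl squarate, and C4–C5 (indolyl, OCH3) is an enol ether.
4. Forward order: both indole rings are bought. 6-Methoxyindole is silylated, brominated, lithiated and joined to dimethyl squarate; the aldehyde is turned into a lithiated bromo enol ether that adds to the resulting dione; heating closes the central benzene ring, the only ring made; methylation, desilylation and debenzylation follow.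
5. Stereochemistry: the target has no stereocentre. The carbinol carbon of the cyclobutenone is formed racemic and becomes aromatic, and the enol ether geometry has no bearing on the constitution of the ring-expanded product.

Key step: step 8

Assumption: the two indole–arene axes are flanked on the indole side only by C2–H and the peri C4–H and are taken to rotate freely at room temperature, so the target is treated as achiral.

**Route**

Step 1
Reactants: 1 6-methoxy-1H-indole
Product: 3 6-methoxy-1-(triisopropylsilyl)indole, via sodium 6-methoxyindol-1-ide 2 (not isolated)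
Conditions: NaH, THF, 0 °C; then iPr3SiCl, 0 °C → rt
Reagents that add atoms: triisopropylsilyl chloride, CC(C)[Si](Cl)(C(C)C)C(C)C
Why: N-silylation of the sodium indolide is a standard protection, and the bulky silyl group later shields C2 and keeps a C3 anion from migrating.

Step 2
Reactants: 3 6-methoxy-1-(triisopropylsilyl)indole
Product: 4 3-bromo-6-methoxy-1-(triisopropylsilyl)indole
Conditions: NBS (1 equiv), THF, −78 °C → rt
Reagents that add atoms: N-bromosuccinimide, O=C1CCC(=O)N1Br
Why: Electrophilic aromatic bromination takes place at C3, the enamine-like carbon of the indole, while the N-silyl group blocks nitrogen and C2.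

Step 3
Reactants: 4 3-bromo-6-methoxy-1-(triisopropylsilyl)indole; 5 dimethyl squarate
Product: 8 3-methoxy-4-[6-methoxy-1-(triisopropylsilyl)indol-3-yl]cyclobut-3-ene-1,2-dione, via 3-lithio-6-methoxy-1-(triisopropylsilyl)indole 6 (not isolated), via lithium alkoxide of the squarate adduct 7 (not isolated)
Conditions: t-BuLi (2 equiv), THF, −78 °C; cannulate into 5, THF, −78 °C; (CF3CO)2O, −78 °C; aq. NaHCO3
Reagents that add atoms: none
Why: Bromine–lithium exchange gives the C3-lithioindole, which adds 1,2 to one squarate carbonyl, and O-trifluoroacetylation of the alkoxide then triggers the allylic transposition with loss of one methoxy methyl, the standard conversion of a squarate into a 3-aryl-4-alkoxycyclobutenedione.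

Step 4
Reactants: 9 5-(benzyloxy)-1H-indole-3-carbaldehyde
Product: 11 5-(benzyloxy)-1-(triisopropylsilyl)indole-3-carbaldehyde, via sodium 5-(benzyloxy)-3-formylindol-1-ide 10 (not isolated)
Conditions: NaH, THF, 0 °C; then iPr3SiCl, 0 °C → rt
Reagents that add atoms: triisopropylsilyl chloride, CC(C)[Si](Cl)(C(C)C)C(C)C
Why: N-silylation removes the acidic N–H that would quench the ylide and the organolithium used later and restores the electrophilicity of the vinylogous formamide carbonyl.

Step 5
Reactants: 11 5-(benzyloxy)-1-(triisopropylsilyl)indole-3-carbaldehyde; 12 (methoxymethyl)triphenylphosphonium chloride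
Product: 14 5-(benzyloxy)-3-(2-methoxyvinyl)-1-(triisopropylsilyl)indole (E/Z mixture), via (methoxymethylene)triphenylphosphorane 13 (not isolated)
Conditions: 12, NaN(SiMe3)2, THF, 0 °C; then 11, 0 °C → rt
Reagents that add atoms: none
Why: Wittig olefination with the non-stabilised methoxymethylene ylide converts the aldehyde into the enol ether, and its geometry is unimportant because the next step destroys and re-forms the double bond.

Step 6
Reactants: 14 5-(benzyloxy)-3-(2-methoxyvinyl)-1-(triisopropylsilyl)indole (E/Z mixture)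
Product: 16 (Z)-5-(benzyloxy)-3-(1-bromo-2-methoxyvinyl)-1-(triisopropylsilyl)indole (bromine cis to methoxy), via 1,2-dibromo ether 15 (not isolated)
Conditions: Br2 (1 equiv), CH2Cl2, −78 °C; then Et3N, −78 °C → rt
Reagents that add atoms: bromine, BrBr
Why: This is the bromination–dehydrobromination of an enol ether, the way 2-bromovinyl ethers and 5-bromo-3,4-dihydro-2H-pyran are made: bromine adds across the electron-rich double bond, the amine removes HBr through the oxocarbenium ion so that bromine stays on the indole-bearing carbon, and the isomer that keeps the bulky indole trans to the methoxy group should predominate.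

Step 7
Reactants: 16 (Z)-5-(benzyloxy)-3-(1-bromo-2-methoxyvinyl)-1-(triisopropylsilyl)indole; 8 3-methoxy-4-[6-methoxy-1-(triisopropylsilyl)indol-3-yl]cyclobut-3-ene-1,2-dione
Product: 18 rac-4-{(Z)-1-[5-(benzyloxy)-1-(triisopropylsilyl)indol-3-yl]-2-methoxyvinyl}-4-hydroxy-3-methoxy-2-[6-methoxy-1-(triisopropylsilyl)indol-3-yl]cyclobut-2-en-1-one, via 1-indolyl-2-methoxyvinyllithium 17 (not isolated)
Conditions: 16, t-BuLi (2 equiv), THF, −78 °C; cannulate into 8, THF, −78 °C; sat. aq. NH4Cl, −78 °C
Reagents that add atoms: none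
Why: Bromine–lithium exchange with retention gives a vinyllithium whose lithium is cis to the methoxy oxygen and therefore cannot undergo anti β-elimination, and it adds 1,2 to the carbonyl next to the methoxy-bearing ring carbon because the other carbonyl is a vinylogous ester flanked by the bulky silylindole, the regiochemistry known for organolithium additions to 3-alkoxy-4-arylcyclobutenediones; the carbinol centre forms racemic and is lost in step 8.

Step 8
Reactants: 18 rac-4-{(Z)-1-[5-(benzyloxy)-1-(triisopropylsilyl)indol-3-yl]-2-methoxyvinyl}-4-hydroxy-3-methoxy-2-[6-methoxy-1-(triisopropylsilyl)indol-3-yl]cyclobut-2-en-1-one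
Product: 21 5-[5-(benzyloxy)-1-(triisopropylsilyl)indol-3-yl]-3,6-dimethoxy-2-[6-methoxy-1-(triisopropylsilyl)indol-3-yl]benzene-1,4-diol, via hydroxy dienylketene 19 (not isolated), via cyclohexa-2,4-dienone 20 (not isolated)
Conditions: PhMe (degassed), 110 °C, Ar
Reagents that add atoms: none
Why: Heat opens the cyclobutenone by a conrotatory four-electron electrocyclic cleavage of the bond between the carbonyl carbon and the carbinol carbon to give hydroxy dienylketene 19, whose ketene carbon then bonds to the terminal CH(OCH3) carbon, and enolisation of dienone 20 gives the hydroquinone. The closest known reaction is the Moore rearrangement of squarate-derived 4-alkenyl-4-hydroxycyclobutenones to hydroquinones. The central six-membered carbocycle closes by a six-electron electrocyclization of the triene made up of the ketene C=C bond and the two alkene units, the new bond being C5–C6 of the target ring. No stereocentre survives: the carbinol carbon becomes sp2 and the transient sp3 carbon of 20 is erased by tautomerisation. The step needs the alkenyl group to rotate inward toward the ketene, and this is secured by the donor hydroxyl on the same carbon, which prefers outward rotation. The para relationship of the indoles is already fixed in 18, where one indole sits on the ring carbon next to the carbonyl and the other on the inner alkene carbon, and the enol ether geometry is irrelevant because its terminal carbon becomes aromatic.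

Step 9
Reactants: 21 5-[5-(benzyloxy)-1-(triisopropylsilyl)indol-3-yl]-3,6-dimethoxy-2-[6-methoxy-1-(triisopropylsilyl)indol-3-yl]benzene-1,4-diol (used crude, kept under argon)
Product: 22 5-(benzyloxy)-3-{2,3,5,6-tetramethoxy-4-[6-methoxy-1-(triisopropylsilyl)indol-3-yl]phenyl}-1-(triisopropylsilyl)indole
Conditions: Me2SO4, K2CO3, acetone, reflux, Ar
Reagents that add atoms: dimethyl sulfate, COS(=O)(=O)OC
Why: Williamson O-methylation of both phenols should proceed with carbonate in acetone, a base too weak to cleave the N–Si bonds or to N-methylate, while exclusion of air keeps the hydroquinone from oxidising.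

Step 10
Reactants: 22 5-(benzyloxy)-3-{2,3,5,6-tetramethoxy-4-[6-methoxy-1-(triisopropylsilyl)indol-3-yl]phenyl}-1-(triisopropylsilyl)indole
Product: 23 5-(benzyloxy)-3-[2,3,5,6-tetramethoxy-4-(6-methoxy-1H-indol-3-yl)phenyl]-1H-indole
Conditions: Bu4NF, THF, 0 °C → rt
Reagents that add atoms: none
Why: Fluoride-induced cleavage of the N–Si bonds (desilylation) frees both indole N–H groups and leaves aryl methyl and benzyl ethers untouched.

Step 11
Reactants: 23 5-(benzyloxy)-3-[2,3,5,6-tetramethoxy-4-(6-methoxy-1H-indol-3-yl)phenyl]-1H-indole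
Product: 24 3-[2,3,5,6-tetramethoxy-4-(6-methoxy-1H-indol-3-yl)phenyl]-1H-indol-5-ol
Conditions: H2 (1 atm), 10% Pd/C, EtOAc–MeOH, rt
Reagents that add atoms: none
Why: Catalytic hydrogenolysis of the benzyl aryl ether liberates the phenol, and indoles and aryl methyl ethers are inert to hydrogen at atmospheric pressure and room temperature.

**Compound list**

1 | 6-methoxy-1H-indole | COc1ccc2cc[nH]c2c1 | starting material
2 | sodium 6-methoxyindol-1-ide | COc1ccc2cc[n-]c2c1.[Na+] | intermediate
3 | 6-methoxy-1-(triisopropylsilyl)indole | COc1ccc2ccn([Si](C(C)C)(C(C)C)C(C)C)c2c1 | intermediate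
4 | 3-bromo-6-methoxy-1-(triisopropylsilyl)indole | COc1ccc2c(Br)cn([Si](C(C)C)(C(C)C)C(C)C)c2c1 | intermediate
5 | dimethyl squarate | COC1=C(OC)C(=O)C1=O | starting material
6 | 3-lithio-6-methoxy-1-(triisopropylsilyl)indole | [Li]c1cn([Si](C(C)C)(C(C)C)C(C)C)c2cc(OC)ccc12 | intermediate
7 | lithium alkoxide of rac-4-hydroxy-2,3-dimethoxy-4-[6-methoxy-1-(triisopropylsilyl)indol-3-yl]cyclobut-2-en-1-one | [Li]OC1(c2cn([Si](C(C)C)(C(C)C)C(C)C)c3cc(OC)ccc23)C(OC)=C(OC)C1=O | intermediate
8 | 3-methoxy-4-[6-methoxy-1-(triisopropylsilyl)indol-3-yl]cyclobut-3-ene-1,2-dione | COC1=C(c2cn([Si](C(C)C)(C(C)C)C(C)C)c3cc(OC)ccc23)C(=O)C1=O | intermediate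
9 | 5-(benzyloxy)-1H-indole-3-carbaldehyde | O=Cc1c[nH]c2ccc(OCc3ccccc3)cc12 | starting material
10 | sodium 5-(benzyloxy)-3-formylindol-1-ide | O=Cc1c[n-]c2ccc(OCc3ccccc3)cc12.[Na+] | intermediate
11 | 5-(benzyloxy)-1-(triisopropylsilyl)indole-3-carbaldehyde | O=Cc1cn([Si](C(C)C)(C(C)C)C(C)C)c2ccc(OCc3ccccc3)cc12 | intermediate
12 | (methoxymethyl)triphenylphosphonium chloride | COC[P+](c1ccccc1)(c1ccccc1)c1ccccc1.[Cl-] | starting material
13 | (methoxymethylene)triphenylphosphorane | COC=P(c1ccccc1)(c1ccccc1)c1ccccc1 | intermediate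
14 | 5-(benzyloxy)-3-(2-methoxyvinyl)-1-(triisopropylsilyl)indole, E/Z mixture | COC=Cc1cn([Si](C(C)C)(C(C)C)C(C)C)c2ccc(OCc3ccccc3)cc12 | intermediate
15 | 5-(benzyloxy)-3-(1,2-dibromo-2-methoxyethyl)-1-(triisopropylsilyl)indole, mixture of diastereomers | COC(Br)C(Br)c1cn([Si](C(C)C)(C(C)C)C(C)C)c2ccc(OCc3ccccc3)cc12 | intermediate
16 | (Z)-5-(benzyloxy)-3-(1-bromo-2-methoxyvinyl)-1-(triisopropylsilyl)indole | CO/C=C(\Br)c1cn([Si](C(C)C)(C(C)C)C(C)C)c2ccc(OCc3ccccc3)cc12 | intermediate
17 | {1-[5-(benzyloxy)-1-(triisopropylsilyl)indol-3-yl]-2-methoxyvinyl}lithium, lithium cis to methoxy | CO/C=C(\[Li])c1cn([Si](C(C)C)(C(C)C)C(C)C)c2ccc(OCc3ccccc3)cc12 | intermediate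
18 | rac-4-{(Z)-1-[5-(benzyloxy)-1-(triisopropylsilyl)indol-3-yl]-2-methoxyvinyl}-4-hydroxy-3-methoxy-2-[6-methoxy-1-(triisopropylsilyl)indol-3-yl]cyclobut-2-en-1-one | COc1ccc2c(C3=C(OC)C(O)(/C(=C\OC)c4cn([Si](C(C)C)(C(C)C)C(C)C)c5ccc(OCc6ccccc6)cc45)C3=O)cn([Si](C(C)C)(C(C)C)C(C)C)c2c1 | intermediate
19 | (3Z,5Z)-5-[5-(benzyloxy)-1-(triisopropylsilyl)indol-3-yl]-4-hydroxy-3,6-dimethoxy-2-[6-methoxy-1-(triisopropylsilyl)indol-3-yl]hexa-1,3,5-trien-1-one | COc1ccc2c(C(=C=O)/C(OC)=C(O)\C(=C/OC)c3cn([Si](C(C)C)(C(C)C)C(C)C)c4ccc(OCc5ccccc5)cc34)cn([Si](C(C)C)(C(C)C)C(C)C)c2c1 | intermediate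
20 | rac-5-[5-(benzyloxy)-1-(triisopropylsilyl)indol-3-yl]-4-hydroxy-3,6-dimethoxy-2-[6-methoxy-1-(triisopropylsilyl)indol-3-yl]cyclohexa-2,4-dien-1-one | COc1ccc2c(C3=C(OC)C(O)=C(c4cn([Si](C(C)C)(C(C)C)C(C)C)c5ccc(OCc6ccccc6)cc45)C(OC)C3=O)cn([Si](C(C)C)(C(C)C)C(C)C)c2c1 | intermediate
21 | 5-[5-(benzyloxy)-1-(triisopropylsilyl)indol-3-yl]-3,6-dimethoxy-2-[6-methoxy-1-(triisopropylsilyl)indol-3-yl]benzene-1,4-diol | COc1ccc2c(-c3c(O)c(OC)c(-c4cn([Si](C(C)C)(C(C)C)C(C)C)c5ccc(OCc6ccccc6)cc45)c(O)c3OC)cn([Si](C(C)C)(C(C)C)C(C)C)c2c1 | intermediate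
22 | 5-(benzyloxy)-3-{2,3,5,6-tetramethoxy-4-[6-methoxy-1-(triisopropylsilyl)indol-3-yl]phenyl}-1-(triisopropylsilyl)indole | COc1ccc2c(-c3c(OC)c(OC)c(-c4cn([Si](C(C)C)(C(C)C)C(C)C)c5ccc(OCc6ccccc6)cc45)c(OC)c3OC)cn([Si](C(C)C)(C(C)C)C(C)C)c2c1 | intermediate
23 | 5-(benzyloxy)-3-[2,3,5,6-tetramethoxy-4-(6-methoxy-1H-indol-3-yl)phenyl]-1H-indole | COc1ccc2c(-c3c(OC)c(OC)c(-c4c[nH]c5ccc(OCc6ccccc6)cc45)c(OC)c3OC)c[nH]c2c1 | intermediate
24 | 3-[2,3,5,6-tetramethoxy-4-(6-methoxy-1H-indol-3-yl)phenyl]-1H-indol-5-ol | COc1ccc2c(-c3c(OC)c(OC)c(-c4c[nH]c5ccc(O)cc45)c(OC)c3OC)c[nH]c2c1 | target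

**Step count and risks**

Total step count: 11. Longest linear sequence: 8 steps (steps 4 to 11 from aldehyde 9; the branch from 6-methoxyindole, steps 1 to 3 and 7 to 11, is equally long).

Steps most likely to fail:

1. Step 6. Bromine may attack the electron-rich silylindole nucleus as well as the enol ether. The dibromide may also lose HBr in the wrong sense, through ionisation of the indolylmethyl C–Br bond instead of the α-bromo ether, or give a mixture of bromide geometries; the minor geometry would put lithium anti to methoxy in step 7 and invite β-elimination.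
   Fallback, setting out from aldehyde 9 and returning at bromo enol ether 16: the nitrogen is first given an electron-withdrawing carbamate so that the ring neither competes for bromine nor assists benzylic ionisation.
   - Boc2O and catalytic 4-(dimethylamino)pyridine in MeCN should convert 9 into tert-butyl 5-(benzyloxy)-3-formylindole-1-carboxylate F1.
   - Wittig reaction with ylide 13 should give the N-Boc enol ether tert-butyl 5-(benzyloxy)-3-(2-methoxyvinyl)indole-1-carboxylate F2.
   - Br2 in CH2Cl2 at −78 °C should give the dibromide tert-butyl 5-(benzyloxy)-3-(1,2-dibromo-2-methoxyethyl)indole-1-carboxylate F3, from which Et3N removes HBr to give tert-butyl (Z)-5-(benzyloxy)-3-(1-bromo-2-methoxyvinyl)indole-1-carboxylate F4.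
   - K2CO3 in MeOH should remove the carbamate and give (Z)-5-(benzyloxy)-3-(1-bromo-2-methoxyvinyl)-1H-indole F5.
   - NaH, by way of the sodium salt of the bromo enol ether F6, followed by iPr3SiCl should give 16.

2. Step 7. The silylindole pushes electron density into the very carbonyl that must be attacked, so the addition may be slow or partly misdirected to the vinylogous-ester carbonyl. The doubly allylic tertiary carbinol may also ionise during isolation; a cold neutral quench and base-washed silica are the first precautions.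
   Fallback, setting out from dione 8 and returning at 23: the electrophile is re-tuned by exchanging the N-silyl group of the squarate-bound indole for a carbamate, which makes that indole an ordinary weakly donating aryl group.
   - Bu4NF buffered with AcOH in THF at 0 °C should give 3-methoxy-4-(6-methoxy-1H-indol-3-yl)cyclobut-3-ene-1,2-dione F7.
   - Boc2O and catalytic 4-(dimethylamino)pyridine should give tert-butyl 6-methoxy-3-(2-methoxy-3,4-dioxocyclobut-1-en-1-yl)indole-1-carboxylate F8.
   - Addition of vinyllithium 17 (from 16 as in step 7) should give the N-Boc cyclobutenone F9.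
   - Heating in toluene as in step 8 should lead through the N-Boc dienylketene F10 and the N-Boc cyclohexadienone F11 to the N-Boc hydroquinone F12.
   - Me2SO4 and K2CO3 should give the N-Boc tetramethyl ether F13.
   - Bu4NF at room temperature should remove the remaining silyl group and give the mono-Boc bis-indole F14, and K2CO3 in warm MeOH–THF should then remove the carbamate to give 23.

3. Step 8. The very electron-rich hydroquinone may oxidise partially in the hot solution or during work-up, so that a mixture of oxidation levels reaches the methylation and methylates poorly.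
   Fallback, setting out from cyclobutenone 18 and returning at 22: the oxidation is driven to completion on purpose and the material is purified at the quinone level.
   - After the thermolysis the crude product is stirred with Ag2O in ether to give 2-[5-(benzyloxy)-1-(triisopropylsilyl)indol-3-yl]-3,6-dimethoxy-5-[6-methoxy-1-(triisopropylsilyl)indol-3-yl]cyclohexa-2,5-diene-1,4-dione F15, which can be chromatographed and stored.
   - Aqueous Na2S2O4 in THF–EtOAc under argon reduces F15 back to hydroquinone 21, which is methylated in the same flask with K2CO3 and Me2SO4 to give 22.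

**Further compounds**

F1 | step 6 | tert-butyl 5-(benzyloxy)-3-formylindole-1-carboxylate | O=Cc1cn(C(=O)OC(C)(C)C)c2ccc(OCc3ccccc3)cc12
F2 | step 6 | tert-butyl 5-(benzyloxy)-3-(2-methoxyvinyl)indole-1-carboxylate, E/Z mixture | COC=Cc1cn(C(=O)OC(C)(C)C)c2ccc(OCc3ccccc3)cc12
F3 | step 6 | tert-butyl 5-(benzyloxy)-3-(1,2-dibromo-2-methoxyethyl)indole-1-carboxylate, mixture of diastereomers | COC(Br)C(Br)c1cn(C(=O)OC(C)(C)C)c2ccc(OCc3ccccc3)cc12
F4 | step 6 | tert-butyl (Z)-5-(benzyloxy)-3-(1-bromo-2-methoxyvinyl)indole-1-carboxylate | CO/C=C(\Br)c1cn(C(=O)OC(C)(C)C)c2ccc(OCc3ccccc3)cc12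
F5 | step 6 | (Z)-5-(benzyloxy)-3-(1-bromo-2-methoxyvinyl)-1H-indole | CO/C=C(\Br)c1c[nH]c2ccc(OCc3ccccc3)cc12
F6 | step 6 | sodium (Z)-5-(benzyloxy)-3-(1-bromo-2-methoxyvinyl)indol-1-ide | CO/C=C(\Br)c1c[n-]c2ccc(OCc3ccccc3)cc12.[Na+]
F7 | step 7 | 3-methoxy-4-(6-methoxy-1H-indol-3-yl)cyclobut-3-ene-1,2-dione | COC1=C(c2c[nH]c3cc(OC)ccc23)C(=O)C1=O
F8 | step 7 | tert-butyl 6-methoxy-3-(2-methoxy-3,4-dioxocyclobut-1-en-1-yl)indole-1-carboxylate | COC1=C(c2cn(C(=O)OC(C)(C)C)c3cc(OC)ccc23)C(=O)C1=O
F9 | step 7 | tert-butyl rac-3-(3-{(Z)-1-[5-(benzyloxy)-1-(triisopropylsilyl)indol-3-yl]-2-methoxyvinyl}-3-hydroxy-2-methoxy-4-oxocyclobut-1-en-1-yl)-6-methoxyindole-1-carboxylate | COc1ccc2c(C3=C(OC)C(O)(/C(=C\OC)c4cn([Si](C(C)C)(C(C)C)C(C)C)c5ccc(OCc6ccccc6)cc45)C3=O)cn(C(=O)OC(C)(C)C)c2c1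
F10 | step 7 | N-Boc hydroxy dienylketene, the analogue of 19 with tert-butoxycarbonyl on the 6-methoxyindole nitrogen | COc1ccc2c(C(=C=O)/C(OC)=C(O)\C(=C/OC)c3cn([Si](C(C)C)(C(C)C)C(C)C)c4ccc(OCc5ccccc5)cc34)cn(C(=O)OC(C)(C)C)c2c1
F11 | step 7 | N-Boc cyclohexa-2,4-dienone, the racemic analogue of 20 with tert-butoxycarbonyl on the 6-methoxyindole nitrogen | COc1ccc2c(C3=C(OC)C(O)=C(c4cn([Si](C(C)C)(C(C)C)C(C)C)c5ccc(OCc6ccccc6)cc45)C(OC)C3=O)cn(C(=O)OC(C)(C)C)c2c1
F12 | step 7 | tert-butyl 3-{4-[5-(benzyloxy)-1-(triisopropylsilyl)indol-3-yl]-2,5-dihydroxy-3,6-dimethoxyphenyl}-6-methoxyindole-1-carboxylate | COc1ccc2c(-c3c(O)c(OC)c(-c4cn([Si](C(C)C)(C(C)C)C(C)C)c5ccc(OCc6ccccc6)cc45)c(O)c3OC)cn(C(=O)OC(C)(C)C)c2c1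
F13 | step 7 | tert-butyl 3-{4-[5-(benzyloxy)-1-(triisopropylsilyl)indol-3-yl]-2,3,5,6-tetramethoxyphenyl}-6-methoxyindole-1-carboxylate | COc1ccc2c(-c3c(OC)c(OC)c(-c4cn([Si](C(C)C)(C(C)C)C(C)C)c5ccc(OCc6ccccc6)cc45)c(OC)c3OC)cn(C(=O)OC(C)(C)C)c2c1
F14 | step 7 | tert-butyl 3-{4-[5-(benzyloxy)-1H-indol-3-yl]-2,3,5,6-tetramethoxyphenyl}-6-methoxyindole-1-carboxylate | COc1ccc2c(-c3c(OC)c(OC)c(-c4c[nH]c5ccc(OCc6ccccc6)cc45)c(OC)c3OC)cn(C(=O)OC(C)(C)C)c2c1
F15 | step 8 | 2-[5-(benzyloxy)-1-(triisopropylsilyl)indol-3-yl]-3,6-dimethoxy-5-[6-methoxy-1-(triisopropylsilyl)indol-3-yl]cyclohexa-2,5-diene-1,4-dione | COc1ccc2c(C3=C(OC)C(=O)C(c4cn([Si](C(C)C)(C(C)C)C(C)C)c5ccc(OCc6ccccc6)cc45)=C(OC)C3=O)cn([Si](C(C)C)(C(C)C)C(C)C)c2c1
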